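**Overview**

The target is read as a 3-aryl-4-hydroxycoumarin (robustic acid) that has lost its lactone carbon: the two ketone carbons of the benzil are C4 and C3 of the pyranone ring, and the free phenol oxygen ortho to the diketone is the ring oxygen O1. The first retrosynthetic cut therefore puts C2 back between O1 and C3 and removes the C3 ketone oxygen.
The coumarin is then cut at C3–C4 (tethered Claisen condensation) and at the aryl ester C–O bond (4-methoxyphenylacetyl chloride). The chromene is cut at O1–C2 and C4–C4a (aryl propargyl ether Claisen cascade on a symmetric benzoate).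
Forward, the dimethylpyran ring is fused first. The 5-OH is then methylated while the 7-OH is held as an allyl ether. The pyranone ring is closed through the ester tether and finally opened again by aerobic excision of C2 as CO2.
No stereocentre is present. The chromene double bond is necessarily cis because it lies inside the six-membered pyran ring closed by the electrocyclization.

Key step: step 8

Remark: the two transient intermediates of step 8 each carry one stereocentre, should form as racemates, and lose it again in the same flask.

**Route**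

Step 1
Reactants: 1 methyl 2,4,6-trihydroxybenzoate; 2 3-chloro-3-methylbut-1-yne
Product: 3 methyl 2,6-dihydroxy-4-[(2-methylbut-3-yn-2-yl)oxy]benzoate
Conditions: 2 (1.1 equiv), K2CO3 (1.1 equiv), KI (cat.), CuI (cat.), acetone, 50 °C
Reagents that add atoms: none
Why: Copper-catalysed propargylic substitution of the tertiary chloride by a phenoxide should occur at the 4-OH, which is the only hydroxyl not hydrogen-bonded to the ester and the most acidic one.

Step 2
Reactants: 3 methyl 2,6-dihydroxy-4-[(2-methylbut-3-yn-2-yl)oxy]benzoate
Product: 6 methyl 5,7-dihydroxy-2,2-dimethyl-2H-chromene-6-carboxylate, via allenylphenol 4 (not isolated), via ortho-quinone methide 5 (not isolated)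
Conditions: o-xylene, 140 °C, argon
Reagents that add atoms: none
Why: Aryl propargyl ether Claisen rearrangement ([3,3]) followed by a 1,5-hydrogen shift and oxa-6π electrocyclization should give a single chromene, because the two ortho carbons of 3 are equivalent by symmetry and the olefin geometry is fixed by the ring.

Step 3
Reactants: 6 methyl 5,7-dihydroxy-2,2-dimethyl-2H-chromene-6-carboxylate
Product: 7 methyl 5-hydroxy-2,2-dimethyl-7-(prop-2-en-1-yloxy)-2H-chromene-6-carboxylate
Conditions: allyl bromide (1.05 equiv), K2CO3 (1.1 equiv), acetone, rt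
Reagents that add atoms: allyl bromide, C=CCBr
Why: Williamson etherification under steric control should select the 7-OH, which has only C8–H beside it, over the 5-OH wedged between the ester and the peri C4–H, and the remaining hydroxyl is then locked in a hydrogen bond to the ester carbonyl, which should stop a second allylation.

Step 4
Reactants: 7 methyl 5-hydroxy-2,2-dimethyl-7-(prop-2-en-1-yloxy)-2H-chromene-6-carboxylate
Product: 8 methyl 5-methoxy-2,2-dimethyl-7-(prop-2-en-1-yloxy)-2H-chromene-6-carboxylate
Conditions: MeI (excess), K2CO3, DMF, 40 °C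
Reagents that add atoms: iodomethane, CI
Why: Williamson methylation with the smallest electrophile in a dipolar aprotic solvent should overcome the chelation and crowding of the 5-OH, which is the only nucleophilic site left in 7.

Step 5
Reactants: 8 methyl 5-methoxy-2,2-dimethyl-7-(prop-2-en-1-yloxy)-2H-chromene-6-carboxylate
Product: 9 methyl 7-hydroxy-5-methoxy-2,2-dimethyl-2H-chromene-6-carboxylate
Conditions: Pd(PPh3)4 (5 mol %), morpholine (3 equiv), THF, rt
Reagents that add atoms: none
Why: Tsuji–Trost deallylation, in which zerovalent palladium ionises the allyl aryl ether to a π-allyl complex that morpholine captures, is neutral and should leave the ester, both methyl ethers and the chromene olefin untouched.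

Step 6
Reactants: 9 methyl 7-hydroxy-5-methoxy-2,2-dimethyl-2H-chromene-6-carboxylate; 10 4-methoxyphenylacetyl chloride
Product: 11 methyl 5-methoxy-7-{[(4-methoxyphenyl)acetyl]oxy}-2,2-dimethyl-2H-chromene-6-carboxylate
Conditions: 10 (1.2 equiv), pyridine, DMAP (cat.), CH2Cl2, 0 °C → rt
Reagents that add atoms: none
Why: DMAP-catalysed O-acylation (nucleophilic acyl substitution) of the salicylate-type phenol should install the tether, with pyridine chosen over a trialkylamine to limit ketene formation from the arylacetyl chloride.

Step 7
Reactants: 11 methyl 5-methoxy-7-{[(4-methoxyphenyl)acetyl]oxy}-2,2-dimethyl-2H-chromene-6-carboxylate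
Product: 12 4-hydroxy-5-methoxy-3-(4-methoxyphenyl)-8,8-dimethyl-2H,8H-pyrano[3,2-g]chromen-2-one (robustic acid)
Conditions: LiN(SiMe3)2 (2.2 equiv), THF, −78 °C → rt; then 1 M HCl
Reagents that add atoms: none
Why: Intramolecular Claisen (Dieckmann-type) condensation, in which the arylacetate enolate attacks the neighbouring methyl ester in a 6-exo-trig closure and methoxide leaves, should be driven to completion by the second equivalent of base forming the stabilised 4-hydroxycoumarin enolate.

Step 8
Reactants: 12 4-hydroxy-5-methoxy-3-(4-methoxyphenyl)-8,8-dimethyl-2H,8H-pyrano[3,2-g]chromen-2-one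
Product: 15 1-(7-hydroxy-5-methoxy-2,2-dimethyl-2H-chromen-6-yl)-2-(4-methoxyphenyl)ethane-1,2-dione (target), via hydroperoxydione 13 (not isolated), via hydroperoxy ketoacid 14 (not isolated)
Conditions: O2 (1 atm), Cu(OAc)2 (10 mol %), pyridine–H2O, rt; then 1 M HCl
Reagents that add atoms: dioxygen, O=O
Why: Pyridine ionises the vinylogous acid 12 to its enolate, Cu(OAc)2 (divalent copper, regenerated by O2) oxidises it by one electron to a C3 radical stabilised by the aryl group and both carbonyls, and this radical captures O2 to give hydroperoxide 13, which makes the new C3–O bond. In 13 C3 is quaternary and the aryl lactone can no longer enolise, so water under pyridine catalysis should open it at C2 to the α-hydroperoxy β-keto acid 14 and release O1 as the phenol. The carboxylate of 14 then fragments in a Grob-type decarboxylation, the C2–C3 electrons forming the C3=O bond as the O–O bond breaks, so that C2 leaves as CO2 and the 1,2-diketone appears directly. The closest known reactions are the copper-mediated aerobic oxygenative cleavage of 2-aryl-1,3-dicarbonyl compounds to 1,2-diketones and the oxidative hydrolytic decarboxylation of 3-substituted 4-hydroxycoumarins to ortho-hydroxyaryl α-oxygenated ketones. No ring closes and no stereocentre remains, since the C3 centre of 13 and 14 is racemic and is destroyed. The step needs oxidation at C3 only and cleavage of C2–C3 rather than C3–C4: the first is secured because C3 of the enolate is the only ionised carbon nucleophile while the chromene olefin and the anisyl ring are inert to O2, the second because the aryl lactone carbonyl C2 is far more electrophilic than the C4 ketone, which is deactivated by three oxygen donors on its arene and shielded by the 5-methoxy group.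

**Compound list**

1 | methyl 2,4,6-trihydroxybenzoate | COC(=O)c1c(O)cc(O)cc1O | starting material
2 | 3-chloro-3-methylbut-1-yne | CC(C)(Cl)C#C | starting material
3 | methyl 2,6-dihydroxy-4-[(2-methylbut-3-yn-2-yl)oxy]benzoate | COC(=O)c1c(O)cc(OC(C)(C)C#C)cc1O | intermediate
4 | methyl 2,4,6-trihydroxy-3-(3-methylbuta-1,2-dien-1-yl)benzoate (transient allenylphenol) | COC(=O)c1c(O)cc(O)c(C=C=C(C)C)c1O | intermediate
5 | methyl (3Z)-2,6-dihydroxy-3-(3-methylbut-2-en-1-ylidene)-4-oxocyclohexa-1,5-diene-1-carboxylate (transient ortho-quinone methide) | COC(=O)C1=C(O)/C(=C/C=C(C)C)C(=O)C=C1O | intermediate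
6 | methyl 5,7-dihydroxy-2,2-dimethyl-2H-chromene-6-carboxylate | COC(=O)c1c(O)cc2c(c1O)C=CC(C)(C)O2 | intermediate
7 | methyl 5-hydroxy-2,2-dimethyl-7-(prop-2-en-1-yloxy)-2H-chromene-6-carboxylate | COC(=O)c1c(OCC=C)cc2c(c1O)C=CC(C)(C)O2 | intermediate
8 | methyl 5-methoxy-2,2-dimethyl-7-(prop-2-en-1-yloxy)-2H-chromene-6-carboxylate | COC(=O)c1c(OCC=C)cc2c(c1OC)C=CC(C)(C)O2 | intermediate
9 | methyl 7-hydroxy-5-methoxy-2,2-dimethyl-2H-chromene-6-carboxylate | COC(=O)c1c(O)cc2c(c1OC)C=CC(C)(C)O2 | intermediate
10 | 4-methoxyphenylacetyl chloride | COc1ccc(CC(=O)Cl)cc1 | starting material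
11 | methyl 5-methoxy-7-{[(4-methoxyphenyl)acetyl]oxy}-2,2-dimethyl-2H-chromene-6-carboxylate | COC(=O)c1c(OC(=O)Cc2ccc(OC)cc2)cc2c(c1OC)C=CC(C)(C)O2 | intermediate
12 | 4-hydroxy-5-methoxy-3-(4-methoxyphenyl)-8,8-dimethyl-2H,8H-pyrano[3,2-g]chromen-2-one (robustic acid) | COc1ccc(C2=C(O)c3c(OC2=O)cc4OC(C)(C)C=Cc4c3OC)cc1 | intermediate
13 | 3-hydroperoxy-5-methoxy-3-(4-methoxyphenyl)-8,8-dimethyl-pyrano[3,2-g]chromene-2,4(3H,8H)-dione (racemic, transient) | COc1ccc(C2(OO)C(=O)c3c(OC2=O)cc4OC(C)(C)C=Cc4c3OC)cc1 | intermediate
14 | 2-hydroperoxy-3-(7-hydroxy-5-methoxy-2,2-dimethyl-2H-chromen-6-yl)-2-(4-methoxyphenyl)-3-oxopropanoic acid (racemic, transient) | COc1ccc(C(OO)(C(=O)O)C(=O)c2c(O)cc3OC(C)(C)C=Cc3c2OC)cc1 | intermediate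
15 | 1-(7-hydroxy-5-methoxy-2,2-dimethyl-2H-chromen-6-yl)-2-(4-methoxyphenyl)ethane-1,2-dione (CNP0170833.0) | COc1ccc(C(=O)C(=O)c2c(O)cc3c(c2OC)C=CC(C)(C)O3)cc1 | target

**Step count and risks**

Total step count: 8. Longest linear sequence: 8 (1 → 3 → 6 → 7 → 8 → 9 → 11 → 12 → 15).

The three steps most likely to fail:

1. Step 8. The oxygenation could be followed by fragmentation on the C3–C4 side, by further oxidative cleavage of the diketone, or by copper-mediated oxidation of the electron-rich phenolate that the ring opening releases. The fallback separates ring opening from oxidation and sets out from 12. Hot aqueous NaOH in ethanol under argon should open the lactone to the β-keto acid 3-(7-hydroxy-5-methoxy-2,2-dimethyl-2H-chromen-6-yl)-2-(4-methoxyphenyl)-3-oxopropanoic acid F1, which decarboxylates in the same flask to the deoxybenzoin 1-(7-hydroxy-5-methoxy-2,2-dimethyl-2H-chromen-6-yl)-2-(4-methoxyphenyl)ethan-1-one F2. This is the classical alkaline degradation of 3-aryl-4-hydroxycoumarins. A Riley oxidation of the doubly activated methylene (SeO2, 1,4-dioxane–H2O, 90 °C) should then give the diketone, and the chromene carries no allylic hydrogen that SeO2 could attack. The fallback comes back to the route at 15.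

2. Step 3. Discrimination between the two hydroxyls rests on sterics alone and could be poor, and over-alkylation could compete. The fallback moves the differentiation ahead of the ring fusion and sets out from 3, where the two hydroxyls are equivalent, so mono-allylation (allyl bromide, K2CO3, acetone) has no site problem and should give methyl 2-hydroxy-4-[(2-methylbut-3-yn-2-yl)oxy]-6-(prop-2-en-1-yloxy)benzoate F3. Heating F3 in o-xylene at 140 °C, below the temperature at which the allyl ether itself rearranges, should trigger the propargyl Claisen rearrangement toward the carbon next to the hydrogen-bonded hydroxyl, as is usual for chelated ortho-hydroxy carbonyl arenes. This should give the allenylphenol methyl 2,4-dihydroxy-3-(3-methylbuta-1,2-dien-1-yl)-6-(prop-2-en-1-yloxy)benzoate F4, then the dienone methyl (3Z)-2-hydroxy-3-(3-methylbut-2-en-1-ylidene)-4-oxo-6-(prop-2-en-1-yloxy)cyclohexa-1,5-diene-1-carboxylate F5, and by electrocyclization the route compound 7, where the fallback rejoins.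

3. Step 1. The phloroglucinol-type nucleus could be alkylated on carbon instead of oxygen, or etherified more than once. The fallback builds the chromene by a carbon-first annulation and sets out from 1. Condensation with 3-methylbut-2-enal under ethylenediammonium diacetate catalysis in hot toluene should give the C-alkylated carbinol methyl 2,4,6-trihydroxy-3-(1-hydroxy-3-methylbut-2-en-1-yl)benzoate F6. F6 should lose water through the non-chelated 4-OH to the same ortho-quinone methide 5 and close to 6, where the fallback rejoins the route, so that 2, 3 and 4 are bypassed.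

**Further compounds**

F1 | step 8 | 3-(7-hydroxy-5-methoxy-2,2-dimethyl-2H-chromen-6-yl)-2-(4-methoxyphenyl)-3-oxopropanoic acid | COc1ccc(C(C(=O)O)C(=O)c2c(O)cc3OC(C)(C)C=Cc3c2OC)cc1
F2 | step 8 | 1-(7-hydroxy-5-methoxy-2,2-dimethyl-2H-chromen-6-yl)-2-(4-methoxyphenyl)ethan-1-one | COc1ccc(CC(=O)c2c(O)cc3OC(C)(C)C=Cc3c2OC)cc1
F3 | step 3 | methyl 2-hydroxy-4-[(2-methylbut-3-yn-2-yl)oxy]-6-(prop-2-en-1-yloxy)benzoate | COC(=O)c1c(O)cc(OC(C)(C)C#C)cc1OCC=C
F4 | step 3 | methyl 2,4-dihydroxy-3-(3-methylbuta-1,2-dien-1-yl)-6-(prop-2-en-1-yloxy)benzoate | COC(=O)c1c(OCC=C)cc(O)c(C=C=C(C)C)c1O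
F5 | step 3 | methyl (3Z)-2-hydroxy-3-(3-methylbut-2-en-1-ylidene)-4-oxo-6-(prop-2-en-1-yloxy)cyclohexa-1,5-diene-1-carboxylate | COC(=O)C1=C(O)/C(=C/C=C(C)C)C(=O)C=C1OCC=C
F6 | step 1 | methyl 2,4,6-trihydroxy-3-(1-hydroxy-3-methylbut-2-en-1-yl)benzoate | COC(=O)c1c(O)cc(O)c(C(O)C=C(C)C)c1O
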